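## The problem

Euchrenone b1 (14) is a 3-aryl-4H-chromen-4-one: ring A is fused to the pyranone ring C through C4a–C8a, and ring B hangs from C3. It has no stereocentre, so the task is one of placement and survival, not of three-dimensional control. Ring A is fully substituted (O1 at C8a, prenyl at C8, OH at C7, prenyl at C6, OH at C5, the C4 carbonyl at C4a), and ring B carries a third prenyl group at C3′ beside the 4′-hydroxyl. Three 3-methylbut-2-enyl chains must therefore each end up on one defined carbon next to a phenol. These ortho-prenylphenol units are the fragile part: acid adds the phenol across the alkene to give 2,2-dimethylchromans, electrophilic halogen and oxidants attack the trisubstituted alkenes, and hydrogenation is excluded. This rules out benzyl ethers, harsh demethylation and most late oxidations. The phenols make both rings electron-rich, and the 5-OH is hydrogen-bonded to the C4 carbonyl. The feature that opens the plan is C3, which carries ring B, the bond to the C4 carbonyl and the bond to C2, itself tied to ring A through O1. If C2=C3 is read as a dehydrated tertiary alcohol, C3–C4 becomes the central bond of an α-hydroxy ketone; cutting it leaves a ring A aldehyde (C4) and a ring B aryl ketone (C3) already tethered through O1–C2 at the distance of a six-membered ring.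

## Retrosynthesis

**14 to 13 (no skeletal bond cut).** The three phenols of 14 are masked as methoxymethyl ethers in 13. Benzyl ethers cannot be removed beside three alkenes, methyl ethers need reagents that cyclise prenylphenols, and silyl ethers on ring A next to a carbonyl are at risk from the carbonate and amidine bases used later. Methoxymethyl ethers survive organolithium reagents, carbonate, DBU and SOCl2/pyridine and fall together in dilute methanolic acid. The forward step must be mild enough to spare the ortho-prenylphenols it uncovers.

**13 to 12 (C2=C3 read as loss of water).** The pyranone double bond is traced back to a tertiary alcohol at C3, giving the 3-hydroxychroman-4-one 12. Only C2 carries hydrogens next to C3, so the forward dehydration has a single regiochemical outcome and gains the conjugation of the pyranone. The C3 stereocentre of 12 is erased, so 12 can be racemic.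

**12 to 11 (cut C3–C4, open ring C).** 12 is an α-hydroxy ketone, and cutting C3–C4 gives the keto aldehyde 11: a C4 acyl anion equivalent adds to the C3 ketone. Neighbouring cuts are less attractive here. Cutting C3–C1′ (cross-coupling of a 3-halochromone) requires electrophilic halogenation in the presence of two prenyl groups, and cutting C4–C4a (acylation of ring A) requires acid and regiocontrol on a phloroglucinol. The C3–C4 cut splits the molecule into two arene halves of similar size joined by one ether bond, and the forward reaction is redox-neutral, metal-free and without by-product. It asks for the aldehyde, flanked by two oxygen substituents, to form the carbene adduct faster than base can enolise the O–CH2 ketone.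

**11 to 4 and 10 (cut O1–C2).** The ether bond is made by alkylating the free phenol of salicylaldehyde 4 with α-chloro ketone 10. Bringing the ketone in complete means the ring A aldehyde never meets an organometallic reagent and needs no masking. The forward reaction must stop at the ether and not go on to base-induced cyclocondensation.

**10 to 7 and 8; 7 to 6; 6 to 5 and 2.** The aryl–carbonyl bond of 10 comes from aryllithium 9 (from bromide 7) and the commercial chloroacetyl Weinreb amide 8, which gives the α-chloro ketone in one step without halogenating a ketone beside a prenyl alkene. 7 is the methoxymethyl ether of 6, and 6 is the ortho-C-prenylation product of 4-bromophenol 5 with prenyl bromide 2, the para position being blocked by bromine.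

**4 to 3; 3 to 1 and 2.** 4 is the bis(methoxymethyl) ether of 3 in which the hydroxyl chelated to the formyl group stays free, the usual outcome for 2,4,6-trihydroxyaryl carbonyl compounds. 3 comes from twofold C-prenylation of 2,4,6-trihydroxybenzaldehyde 1 with 2 at the only two free ring carbons. The reaction is short but its selectivity is modest, and a slower, unambiguous route is held in reserve.

## Roads not taken

**Alternative 1:** The cut removes the three aryl–CH2 bonds (C6, C8 and C3′) and takes the side chains back to O-allyl groups on commercial genistein A1.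
- Forward: A1 is allylated on all three oxygens to give A2. Heating A2 at about 200 °C in a high-boiling aniline solvent sets off three aromatic Claisen rearrangements. The 4′-O-allyl goes to C3′ and the 5-O-allyl can only go to C6. The 7-O-allyl goes to C8 or C6, with a Cope relay moving a chain on when an ortho carbon is filled. The product is 6,8,3′-triallylgenistein A3, and threefold ruthenium-carbene cross-metathesis with 2-methylbut-2-ene A4 would then give 14.
- Merits: about four steps from an intact isoflavone, no final deprotection, and a regiochemical outcome that converges in principle.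
- Weak points: the chelated 5-OH of A1 resists allylation, and its allyl ether tends to cleave on heating. Ortho-allylphenols at this temperature add their hydroxyl across the alkene. The two ring A migrations depend on each other, so partly rearranged and cyclised isomers are to be expected. Three allyl groups beside free phenols must then all undergo metathesis completely; mixed allyl/prenyl products differ by two methyl groups and would be hard to separate, and ruthenium hydrides isomerise ortho-allylphenols to propenylphenols.
- Comparison: in step count this road is clearly better than the chosen plan (about four steps against nine), and it avoids a final acid treatment. The chosen plan sets against this positional certainty (each prenyl group is installed as prenyl on a carbon fixed by the building block), the absence of any step above about 50 °C, and intermediates that differ enough to be purified.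

**Alternative 2:** The cut removes four bonds of ring A (C8–C8a, C5–C6, C7–C8, C5–C4a), so that ring A is assembled on a preformed pyranone.
- Forward: irradiation of diazoketone A5 with siloxyalkyne A6 causes a Wolff rearrangement in which the pyranone carbon migrates (C8–C8a). A ketene–alkyne (2+2) cycloaddition follows (C5–C6 and C7–C8), then four-electron ring opening, six-electron ring closure (C5–C4a) and tautomerisation to the bis-silyl ether A7. Fluoride would remove both silyl groups to give 14.
- Merits: one step builds the hexasubstituted ring A with the substitution pattern dictated by mechanism. It is the most convergent of the roads, and the final deprotection by fluoride is gentler on prenylphenols than the acid step of the chosen plan.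
- Weak points: A5 carries a prenyl chain on the diazo carbon, and carbenes of this type undergo a 1,2-hydride shift to enones in competition with the Wolff rearrangement. The 4-pyranone chromophore is itself photolabile. Both partners need several steps each, so the total count exceeds that of the chosen plan.
- Comparison: this road is more convergent and its end game is milder. The chosen plan sets against this building blocks that are two or three steps from commercial phenols and a key step whose substrate class is established.

**Alternative 3:** The cut removes C2′–C3′ and C4′–C5′ of ring B.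
- Forward: the 2-pyranone A8, which carries the chromone at its 5-position, adds siloxyalkyne A6 in an inverse-demand Diels–Alder reaction. The nucleophilic alkyne carbon bearing the prenyl chain bonds to the electrophilic C6 of the pyranone, and decarboxylative retro-Diels–Alder aromatisation gives ring B in A9. Removal of the silyl and methoxymethyl groups gives 14.
- Merits: the relation of prenyl group and oxygen on ring B is fixed by polarity, and the aromatisation is irreversible.
- Weak points: ring B is the simplest part of the molecule (7 is two steps from 5 in the chosen route), so the key step is spent where no problem lies. The hexasubstituted ring A fused to the pyranone must still be made by other means. A8 would itself come from a coupling at C3 of a chromone, where coupling the complete ring B would give the skeleton directly. The cycloaddition needs heat, under which siloxyalkynes rearrange to silylketenes, and two kinds of protecting group remain at the end.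
- Comparison: apart from offering a late point at which ring B could be varied, this road is not better than the chosen plan in any respect.

Key step: step 7

Assumption: 12 is carried as the racemate; its single stereocentre (C3) is removed in step 8, so no enantiocontrol is sought.

## Route

Step 1
Reactants: 1 2,4,6-trihydroxybenzaldehyde; 2 prenyl bromide (1-bromo-3-methylbut-2-ene, 2.2 equiv)
Product: 3 2,4,6-trihydroxy-3,5-bis(3-methylbut-2-en-1-yl)benzaldehyde
Conditions: KOH (10% aq), 0 °C → rt
Reagents that add atoms: none
Why: C-alkylation of an acylphloroglucinol phenoxide; in water the hydrogen-bonded phenolate reacts at carbon, and C3 and C5 are the only free ring positions, so two equivalents of 2 should give the 3,5-diprenyl compound beside mono- and over-alkylated material that is separated by chromatography.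

Step 2
Reactants: 3 2,4,6-trihydroxy-3,5-bis(3-methylbut-2-en-1-yl)benzaldehyde
Product: 4 2-hydroxy-4,6-bis(methoxymethoxy)-3,5-bis(3-methylbut-2-en-1-yl)benzaldehyde
Conditions: MOMCl (2.2 equiv), i-Pr2NEt, CH2Cl2, 0 °C → rt
Reagents that add atoms: chloromethyl methyl ether (MOMCl), COCCl
Why: O-alkylation with an α-chloro ether (Williamson type); the 4-OH and one of the two equivalent ortho hydroxyls react, while the remaining ortho hydroxyl is held in the hydrogen bond to the formyl oxygen and is not alkylated with an amine base.

Step 3
Reactants: 5 4-bromophenol; 2 prenyl bromide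
Product: 6 4-bromo-2-(3-methylbut-2-en-1-yl)phenol
Conditions: NaH, toluene, 0 °C; then 2, rt
Reagents that add atoms: none
Why: Ortho-C-alkylation of a sodium phenoxide in a non-polar solvent, where the aggregated ion pair shields oxygen and delivers the allylic halide to the ortho carbon; the para position is blocked by bromine and a slight deficit of 2 limits double alkylation.

Step 4
Reactants: 6 4-bromo-2-(3-methylbut-2-en-1-yl)phenol
Product: 7 4-bromo-1-(methoxymethoxy)-2-(3-methylbut-2-en-1-yl)benzene
Conditions: MOMCl, i-Pr2NEt, CH2Cl2, 0 °C → rt
Reagents that add atoms: chloromethyl methyl ether (MOMCl), COCCl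
Why: Standard methoxymethyl protection of a phenol; it removes the acidic proton before lithiation and gives ring B the same protecting group as ring A, so that all three fall in one final operation.

Step 5
Reactants: 7 4-bromo-1-(methoxymethoxy)-2-(3-methylbut-2-en-1-yl)benzene; 8 2-chloro-N-methoxy-N-methylacetamide
Product: 10 2-chloro-1-[4-(methoxymethoxy)-3-(3-methylbut-2-en-1-yl)phenyl]ethan-1-one, via aryllithium 9 (not isolated)
Conditions: n-BuLi, THF, −78 °C; then 8, −78 → 0 °C; aq NH4Cl
Reagents that add atoms: none
Why: Bromine–lithium exchange followed by Weinreb amide acylation; the chelated tetrahedral adduct persists until the quench, so the aryllithium adds only once, and at low temperature the C–Cl bond and the prenyl group are left alone.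

Step 6
Reactants: 4 2-hydroxy-4,6-bis(methoxymethoxy)-3,5-bis(3-methylbut-2-en-1-yl)benzaldehyde; 10 2-chloro-1-[4-(methoxymethoxy)-3-(3-methylbut-2-en-1-yl)phenyl]ethan-1-one
Product: 11 2-{2-[4-(methoxymethoxy)-3-(3-methylbut-2-en-1-yl)phenyl]-2-oxoethoxy}-4,6-bis(methoxymethoxy)-3,5-bis(3-methylbut-2-en-1-yl)benzaldehyde
Conditions: K2CO3, KI (cat.), acetone, rt
Reagents that add atoms: none
Why: Williamson etherification of the phenoxide with an α-halo ketone activated by Finkelstein exchange, forming O1–C2; carbonate at room temperature is chosen because hotter or stronger base would start the Rap–Stoermer aldol condensation to a 2-aroylbenzofuran.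

Step 7
Reactants: 11 2-{2-[4-(methoxymethoxy)-3-(3-methylbut-2-en-1-yl)phenyl]-2-oxoethoxy}-4,6-bis(methoxymethoxy)-3,5-bis(3-methylbut-2-en-1-yl)benzaldehyde
Product: 12 rac-3-hydroxy-5,7-bis(methoxymethoxy)-3-[4-(methoxymethoxy)-3-(3-methylbut-2-en-1-yl)phenyl]-6,8-bis(3-methylbut-2-en-1-yl)chroman-4-one
Conditions: 6,7-dihydro-2-(2,4,6-trimethylphenyl)-5H-pyrrolo[2,1-c][1,2,4]triazol-2-ium chloride (20 mol%), DBU (15 mol%), THF, rt, argon
Reagents that add atoms: none
Why: DBU deprotonates the triazolium salt to the carbene, which adds to the formyl group of 11, and proton transfer gives the enaminol (Breslow intermediate) in which the former aldehyde carbon C4 is nucleophilic. This carbon attacks the tethered aryl ketone carbonyl (C3) to form C3–C4, and proton transfer with release of the carbene leaves the tertiary α-hydroxy ketone 12; the closest known reaction type is the carbene-catalysed intramolecular crossed aldehyde–ketone benzoin reaction that gives 3-hydroxychroman-4-ones. Ring C closes in the 6-exo-trig mode, the ketone C=O lying outside the new ring O1–C2–C3–C4–C4a–C8a. The new stereocentre C3 is not controlled, since the catalyst is achiral and 11 has no other stereocentre, so 12 should form as the racemate, which is sufficient because step 8 removes C3 as a stereocentre. The step needs crossed chemoselectivity, which the substrate secures: only the aldehyde can become the acyl anion equivalent, the ketone is the only acceptor within reach, and intermolecular homo-benzoin between two aldehydes each flanked by two oxygen substituents is disfavoured. It also needs the carbene path to outrun base-induced aldol attack of the O–CH2 ketone on the aldehyde; DBU is therefore kept below the azolium loading, and the aldehyde, deactivated by three oxygen donors and hindered on both sides, is a poor aldol acceptor. The N-mesityl group makes carbene addition to the aldehyde practically irreversible and speeds enaminol formation, ortho-alkoxy groups favour the initial adduct, and exclusion of air prevents oxidation of the enaminol to the acid.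

Step 8
Reactants: 12 rac-3-hydroxy-5,7-bis(methoxymethoxy)-3-[4-(methoxymethoxy)-3-(3-methylbut-2-en-1-yl)phenyl]-6,8-bis(3-methylbut-2-en-1-yl)chroman-4-one
Product: 13 5,7-bis(methoxymethoxy)-3-[4-(methoxymethoxy)-3-(3-methylbut-2-en-1-yl)phenyl]-6,8-bis(3-methylbut-2-en-1-yl)-4H-chromen-4-one
Conditions: SOCl2, pyridine, CH2Cl2, 0 °C → rt
Reagents that add atoms: none
Why: Dehydration of a tertiary alcohol through its chlorosulfite with pyridine as base (E2 elimination); the only β-hydrogens are on C2, so the double bond can form only across C2–C3, and the conjugated pyranone is the driving force; the buffered medium spares the methoxymethyl ethers and the alkenes.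

Step 9
Reactants: 13 5,7-bis(methoxymethoxy)-3-[4-(methoxymethoxy)-3-(3-methylbut-2-en-1-yl)phenyl]-6,8-bis(3-methylbut-2-en-1-yl)-4H-chromen-4-one
Product: 14 Euchrenone b1, 5,7-dihydroxy-3-[4-hydroxy-3-(3-methylbut-2-en-1-yl)phenyl]-6,8-bis(3-methylbut-2-en-1-yl)-4H-chromen-4-one
Conditions: HCl (1 M in MeOH), rt → 40 °C
Reagents that add atoms: none
Why: Acid-catalysed acetal exchange with methanol removes the three methoxymethyl ethers as dimethoxymethane; dilute acid, moderate temperature and a short reaction time are chosen because stronger or longer acid treatment would add the freed phenols across the prenyl double bonds.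

## Compound list

1 | 2,4,6-trihydroxybenzaldehyde | O=Cc1c(O)cc(O)cc1O | starting material
2 | prenyl bromide (1-bromo-3-methylbut-2-ene) | CC(C)=CCBr | starting material
3 | 2,4,6-trihydroxy-3,5-bis(3-methylbut-2-en-1-yl)benzaldehyde | O=Cc1c(O)c(CC=C(C)C)c(O)c(CC=C(C)C)c1O | intermediate
4 | 2-hydroxy-4,6-bis(methoxymethoxy)-3,5-bis(3-methylbut-2-en-1-yl)benzaldehyde | O=Cc1c(O)c(CC=C(C)C)c(OCOC)c(CC=C(C)C)c1OCOC | intermediate
5 | 4-bromophenol | Oc1ccc(Br)cc1 | starting material
6 | 4-bromo-2-(3-methylbut-2-en-1-yl)phenol | CC(C)=CCc1cc(Br)ccc1O | intermediate
7 | 4-bromo-1-(methoxymethoxy)-2-(3-methylbut-2-en-1-yl)benzene | COCOc1ccc(Br)cc1CC=C(C)C | intermediate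
8 | 2-chloro-N-methoxy-N-methylacetamide | CON(C)C(=O)CCl | starting material
9 | [4-(methoxymethoxy)-3-(3-methylbut-2-en-1-yl)phenyl]lithium (not isolated) | [Li]c1ccc(OCOC)c(CC=C(C)C)c1 | intermediate
10 | 2-chloro-1-[4-(methoxymethoxy)-3-(3-methylbut-2-en-1-yl)phenyl]ethan-1-one | O=C(CCl)c1ccc(OCOC)c(CC=C(C)C)c1 | intermediate
11 | 2-{2-[4-(methoxymethoxy)-3-(3-methylbut-2-en-1-yl)phenyl]-2-oxoethoxy}-4,6-bis(methoxymethoxy)-3,5-bis(3-methylbut-2-en-1-yl)benzaldehyde | O=Cc1c(OCOC)c(CC=C(C)C)c(OCOC)c(CC=C(C)C)c1OCC(=O)c1ccc(OCOC)c(CC=C(C)C)c1 | intermediate
12 | rac-3-hydroxy-5,7-bis(methoxymethoxy)-3-[4-(methoxymethoxy)-3-(3-methylbut-2-en-1-yl)phenyl]-6,8-bis(3-methylbut-2-en-1-yl)chroman-4-one (racemic at C3) | COCOc1ccc(C2(O)COc3c(CC=C(C)C)c(OCOC)c(CC=C(C)C)c(OCOC)c3C2=O)cc1CC=C(C)C | intermediate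
13 | 5,7-bis(methoxymethoxy)-3-[4-(methoxymethoxy)-3-(3-methylbut-2-en-1-yl)phenyl]-6,8-bis(3-methylbut-2-en-1-yl)-4H-chromen-4-one | COCOc1ccc(-c2coc3c(CC=C(C)C)c(OCOC)c(CC=C(C)C)c(OCOC)c3c2=O)cc1CC=C(C)C | intermediate
14 | Euchrenone b1, 5,7-dihydroxy-3-[4-hydroxy-3-(3-methylbut-2-en-1-yl)phenyl]-6,8-bis(3-methylbut-2-en-1-yl)-4H-chromen-4-one | CC(C)=CCc1cc(-c2coc3c(CC=C(C)C)c(O)c(CC=C(C)C)c(O)c3c2=O)ccc1O | target

## Step count and risks

Total: 9 steps. Longest linear sequence: 7 steps (steps 3, 4, 5, 6, 7, 8 and 9, from 4-bromophenol 5); the ring A branch (steps 1 and 2) joins at step 6.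

**Step 7 (key step).**
- Risk: formation of the enaminol may be slow, because the aldehyde of 11 is electron-rich and flanked by two oxygen substituents and two nearby prenyl chains. The free base then has time to enolise the O–CH2 ketone, and aldol condensation to a benzofuran, or oxidation of the enaminol by traces of air, would consume the substrate.
- Within the same disconnection, a smaller azolium salt or a weaker amine base would be tried first.
- Fallback: Suzuki–Miyaura coupling, which forms C3–C1′ instead of C3–C4. It sets out from 4 and 7 and returns at 13.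
  - MeMgBr adds to 4 to give 1-[2-hydroxy-4,6-bis(methoxymethoxy)-3,5-bis(3-methylbut-2-en-1-yl)phenyl]ethan-1-ol F1.
  - MnO2 oxidises F1 to 1-[2-hydroxy-4,6-bis(methoxymethoxy)-3,5-bis(3-methylbut-2-en-1-yl)phenyl]ethan-1-one F2.
  - Heating F2 with N,N-dimethylformamide dimethyl acetal gives (E)-3-(dimethylamino)-1-[2-hydroxy-4,6-bis(methoxymethoxy)-3,5-bis(3-methylbut-2-en-1-yl)phenyl]prop-2-en-1-one F3.
  - Iodine with pyridine closes F3 to 3-iodo-5,7-bis(methoxymethoxy)-6,8-bis(3-methylbut-2-en-1-yl)-4H-chromen-4-one F4. The enaminone carbon is far more nucleophilic than the prenyl alkenes, and one equivalent of iodine is used.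
  - Aryllithium 9, made from 7 as in step 5, is trapped with 2-isopropoxy-4,4,5,5-tetramethyl-1,3,2-dioxaborolane to give 2-[4-(methoxymethoxy)-3-(3-methylbut-2-en-1-yl)phenyl]-4,4,5,5-tetramethyl-1,3,2-dioxaborolane F5.
  - Coupling of F4 with F5 (Pd(PPh3)4, aq Na2CO3, 1,2-dimethoxyethane) gives 13.

**Step 1.**
- Risk: poor control over the degree and site of alkylation. Monoalkylation, a second alkylation at an already substituted carbon with loss of aromaticity, and O-alkylation all compete, because each phenoxide carbon and oxygen is nucleophilic.
- Fallback: iterative directed ortho-metalation, which places each chain on a defined carbon. It sets out from 2 and returns at 4.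
  - Phloroglucinol is converted with MOMCl and NaH into 1,3,5-tris(methoxymethoxy)benzene F6.
  - Lithiation between two methoxymethoxy groups (n-BuLi, THF, 0 °C) and alkylation with 2 gives 1,3,5-tris(methoxymethoxy)-2-(3-methylbut-2-en-1-yl)benzene F7.
  - Repeating the operation gives 1,3,5-tris(methoxymethoxy)-2,4-bis(3-methylbut-2-en-1-yl)benzene F8.
  - A third lithiation at the last ring hydrogen and quenching with N,N-dimethylformamide gives 2,4,6-tris(methoxymethoxy)-3,5-bis(3-methylbut-2-en-1-yl)benzaldehyde F9.
  - A trace of HCl in methanol at room temperature removes one of the two equivalent methoxymethyl groups next to the formyl group, which are the most labile because of carbonyl assistance, and gives 4.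

**Step 6.**
- Risk: alkylation of the hindered, hydrogen-bonded phenol of 4 may be slow. Forcing it with heat or stronger base invites enolisation of the product ketone and cyclocondensation onto the aldehyde.
- Fallback: the ketone is made only after the ether bond, so that base never meets aldehyde and enolisable ketone together. It sets out from 4 and returns at 11.
  - 4 is alkylated with 2-bromo-N-methoxy-N-methylacetamide (K2CO3, N,N-dimethylformamide, 50 °C) to give 2-[2-formyl-3,5-bis(methoxymethoxy)-4,6-bis(3-methylbut-2-en-1-yl)phenoxy]-N-methoxy-N-methylacetamide F10. This amide does not enolise under carbonate.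
  - The aldehyde is masked with trimethyl orthoformate and pyridinium p-toluenesulfonate in methanol as the dimethyl acetal 2-[2-(dimethoxymethyl)-3,5-bis(methoxymethoxy)-4,6-bis(3-methylbut-2-en-1-yl)phenoxy]-N-methoxy-N-methylacetamide F11.
  - Aryllithium 9 (from 7) adds to the Weinreb amide to give 2-[2-(dimethoxymethyl)-3,5-bis(methoxymethoxy)-4,6-bis(3-methylbut-2-en-1-yl)phenoxy]-1-[4-(methoxymethoxy)-3-(3-methylbut-2-en-1-yl)phenyl]ethan-1-one F12.
  - Pyridinium p-toluenesulfonate in wet acetone releases the aldehyde and gives 11. The acetal of an electron-rich benzaldehyde hydrolyses far faster than the aryl methoxymethyl ethers.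

**Step 8.**
- Risk: ionisation of the chlorosulfite towards substitution (a tertiary α-chloro ketone) or skeletal rearrangement of the α-hydroxy ketone instead of clean elimination, and partial loss of methoxymethyl groups if the medium turns acidic.
- Fallback: the order of events is reversed and a different elimination mechanism is used. It sets out from 12 and returns at 14.
  - Methanolic HCl first removes the three methoxymethyl groups to give rac-3,5,7-trihydroxy-3-[4-hydroxy-3-(3-methylbut-2-en-1-yl)phenyl]-6,8-bis(3-methylbut-2-en-1-yl)chroman-4-one F13.
  - The free 4′-hydroxyl of F13 then lets the C3 hydroxyl ionise to a quinone-methide-like cation, which loses a proton from C2 on gentle warming in the same medium and gives 14 directly. This saves one step, at the price of a longer acid exposure of the prenylphenols.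

## Further compounds

F1 | step 7 | 1-[2-hydroxy-4,6-bis(methoxymethoxy)-3,5-bis(3-methylbut-2-en-1-yl)phenyl]ethan-1-ol (racemic) | CC(O)c1c(O)c(CC=C(C)C)c(OCOC)c(CC=C(C)C)c1OCOC
F2 | step 7 | 1-[2-hydroxy-4,6-bis(methoxymethoxy)-3,5-bis(3-methylbut-2-en-1-yl)phenyl]ethan-1-one | CC(=O)c1c(O)c(CC=C(C)C)c(OCOC)c(CC=C(C)C)c1OCOC
F3 | step 7 | (E)-3-(dimethylamino)-1-[2-hydroxy-4,6-bis(methoxymethoxy)-3,5-bis(3-methylbut-2-en-1-yl)phenyl]prop-2-en-1-one | CN(C)/C=C/C(=O)c1c(O)c(CC=C(C)C)c(OCOC)c(CC=C(C)C)c1OCOC
F4 | step 7 | 3-iodo-5,7-bis(methoxymethoxy)-6,8-bis(3-methylbut-2-en-1-yl)-4H-chromen-4-one | CC(C)=CCc1c(OCOC)c(CC=C(C)C)c2occ(I)c(=O)c2c1OCOC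
F5 | step 7 | 2-[4-(methoxymethoxy)-3-(3-methylbut-2-en-1-yl)phenyl]-4,4,5,5-tetramethyl-1,3,2-dioxaborolane | COCOc1ccc(B2OC(C)(C)C(C)(C)O2)cc1CC=C(C)C
F6 | step 1 | 1,3,5-tris(methoxymethoxy)benzene | COCOc1cc(OCOC)cc(OCOC)c1
F7 | step 1 | 1,3,5-tris(methoxymethoxy)-2-(3-methylbut-2-en-1-yl)benzene | COCOc1cc(OCOC)c(CC=C(C)C)c(OCOC)c1
F8 | step 1 | 1,3,5-tris(methoxymethoxy)-2,4-bis(3-methylbut-2-en-1-yl)benzene | COCOc1cc(OCOC)c(CC=C(C)C)c(OCOC)c1CC=C(C)C
F9 | step 1 | 2,4,6-tris(methoxymethoxy)-3,5-bis(3-methylbut-2-en-1-yl)benzaldehyde | O=Cc1c(OCOC)c(CC=C(C)C)c(OCOC)c(CC=C(C)C)c1OCOC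
F10 | step 6 | 2-[2-formyl-3,5-bis(methoxymethoxy)-4,6-bis(3-methylbut-2-en-1-yl)phenoxy]-N-methoxy-N-methylacetamide | CON(C)C(=O)COc1c(C=O)c(OCOC)c(CC=C(C)C)c(OCOC)c1CC=C(C)C
F11 | step 6 | 2-[2-(dimethoxymethyl)-3,5-bis(methoxymethoxy)-4,6-bis(3-methylbut-2-en-1-yl)phenoxy]-N-methoxy-N-methylacetamide | CON(C)C(=O)COc1c(C(OC)OC)c(OCOC)c(CC=C(C)C)c(OCOC)c1CC=C(C)C
F12 | step 6 | 2-[2-(dimethoxymethyl)-3,5-bis(methoxymethoxy)-4,6-bis(3-methylbut-2-en-1-yl)phenoxy]-1-[4-(methoxymethoxy)-3-(3-methylbut-2-en-1-yl)phenyl]ethan-1-one | COC(OC)c1c(OCOC)c(CC=C(C)C)c(OCOC)c(CC=C(C)C)c1OCC(=O)c1ccc(OCOC)c(CC=C(C)C)c1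
F13 | step 8 | rac-3,5,7-trihydroxy-3-[4-hydroxy-3-(3-methylbut-2-en-1-yl)phenyl]-6,8-bis(3-methylbut-2-en-1-yl)chroman-4-one | CC(C)=CCc1cc(C2(O)COc3c(CC=C(C)C)c(O)c(CC=C(C)C)c(O)c3C2=O)ccc1O
A1 | alternative 1 | genistein (5,7-dihydroxy-3-(4-hydroxyphenyl)-4H-chromen-4-one) | O=c1c(-c2ccc(O)cc2)coc2cc(O)cc(O)c12
A2 | alternative 1 | 5,7,4′-tri-O-allylgenistein | C=CCOc1ccc(-c2coc3cc(OCC=C)cc(OCC=C)c3c2=O)cc1
A3 | alternative 1 | 6,8,3′-triallylgenistein | C=CCc1cc(-c2coc3c(CC=C)c(O)c(CC=C)c(O)c3c2=O)ccc1O
A4 | alternative 1 | 2-methylbut-2-ene | CC=C(C)C
A5 | alternative 2 | 2-(2-diazo-5-methylhex-4-enoyl)-5-[4-(tert-butyldimethylsilyloxy)-3-(3-methylbut-2-en-1-yl)phenyl]-4H-pyran-4-one | CC(C)=CCC(=[N+]=[N-])C(=O)c1cc(=O)c(-c2ccc(O[Si](C)(C)C(C)(C)C)c(CC=C(C)C)c2)co1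
A6 | alternative 2 | triisopropyl[(5-methylhex-4-en-1-yn-1-yl)oxy]silane | CC(C)=CCC#CO[Si](C(C)C)(C(C)C)C(C)C
A7 | alternative 2 | 7-O-triisopropylsilyl-4′-O-(tert-butyldimethylsilyl) Euchrenone b1 | CC(C)=CCc1cc(-c2coc3c(CC=C(C)C)c(O[Si](C(C)C)(C(C)C)C(C)C)c(CC=C(C)C)c(O)c3c2=O)ccc1O[Si](C)(C)C(C)(C)C
A8 | alternative 3 | 5,7-bis(methoxymethoxy)-6,8-bis(3-methylbut-2-en-1-yl)-3-(2-oxo-2H-pyran-5-yl)-4H-chromen-4-one | CC(C)=CCc1c(OCOC)c(CC=C(C)C)c2occ(-c3ccc(=O)oc3)c(=O)c2c1OCOC
A9 | alternative 3 | 5,7-bis(methoxymethyl)-4′-O-triisopropylsilyl Euchrenone b1 | CC(C)=CCc1cc(-c2coc3c(CC=C(C)C)c(OCOC)c(CC=C(C)C)c(OCOC)c3c2=O)ccc1O[Si](C(C)C)(C(C)C)C(C)C
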